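**Retrosynthetic overview**
- Numbering (germacrane): ring A = C1(=O)–C2=C3–C4(=C15H2)–C5–O–C10; ring B = O–C5–C6–C7–C8–C9–C10; ring C = lactone C6–O–C12(=O)–C11(=C13H2)–C7; C14 = methyl on C10; β = the face of ring B that carries C1.
- The route rests on ring B (O, C5, C6, C7, C8, C9, C10): it is a cyclohexanone ring with one oxygen inserted into its C5–C10 bond, and C7 with C11–C13 is the isopropenyl carbon of (R)-carvone (C5 = carvone C=O, C10 = its methyl-bearing carbon, C8 = its γ-CH2).
- Disconnections, backwards: C8 angelate; ring A at C2=C3 (metathesis of a C10 vinyl ketone with a C4 diene made from a C5 alkyne and ethylene); ring C from the isopropenyl methyl and C6–OH; C5–C4 and C6–O from the ring B lactone through its ketene acetal phosphate; C10–O by Baeyer–Villiger oxygen insertion; quaternary C10 by reductive alkylation of cis-γ-silyloxycarvone.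
- Ring order, forwards: carvone six-membered ring, then ring B (step 7), ring C (step 15), ring A (step 20).

Key step: step 7

Remark: C8 is corrected by Mitsunobu inversion and not through the 2-ene-1,4-dione, which is a hydroquinone tautomer with an epimerisable C7.
Remark: after step 7 ring B is never opened at C5, because an open-chain C5 ketone would be captured by the C8 silyloxy oxygen as a tetrahydrofuran under reductive etherification conditions.
Assumption: centres that are destroyed later (C5 in 16, C1 in 25) are carried as epimer mixtures and left open in the SMILES.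

Step 1
Reactants: 1 (R)-carvone
Product: 2 linear trimethylsilyl dienol ether of carvone (C5–OSiMe3; C5=C10 and C8=C9 double bonds; C7 unchanged)
Conditions: MeMgBr, FeCl3 (cat.), Et2O, −20 °C; then Me3SiCl, Et3N, DMPU, −20 °C → rt
Reagents that add atoms: chlorotrimethylsilane, C[Si](C)(C)Cl
Why: Under iron catalysis the methyl Grignard reagent acts as a base and removes a γ-proton (C8–H) to give the through-conjugated magnesium dienolate, which is silylated on oxygen (γ-deprotonation and silyl dienol ether formation), so the s-cis 1-silyloxy diene needed for γ-oxygenation is obtained without touching C7.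

Step 2
Reactants: 2 linear trimethylsilyl dienol ether
Product: 5 trans-γ-hydroxycarvone (C8–OH β and C7 isopropenyl α), via endoperoxide 3 (not isolated), via hydroperoxide 4 (not isolated)
Conditions: O2, tetraphenylporphyrin (cat.), visible light, CH2Cl2, −78 °C; then MeOH, PPh3, −78 °C → rt
Reagents that add atoms: oxygen, O=O
Why: Singlet oxygen adds to the s-cis 1-silyloxy diene in a [4+2] cycloaddition (photooxygenation of a cyclohexa-1,3-diene) mainly on the face anti to the C7 isopropenyl group, methanol cleaves the bridgehead silyl peroxyketal of 3 to the enone hydroperoxide 4, and PPh3 reduces the O–O bond with retention, so the new C8 centre is trans to C7.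

Step 3
Reactants: 5 trans-γ-hydroxycarvone
Product: 6 cis-γ-(4-nitrobenzoyloxy)carvone (C8 ester α, cis to the C7 isopropenyl group)
Conditions: 4-O2NC6H4CO2H, PPh3, DIAD, THF, 0 °C → rt
Reagents that add atoms: 4-nitrobenzoic acid, O=C(O)c1ccc(cc1)[N+](=O)[O-]
Why: Mitsunobu reaction, in which the oxyphosphonium of the secondary allylic alcohol is displaced by the carboxylate in an SN2 step with inversion at C8, so the C8 oxygen becomes cis to C7 without a carbonyl ever being placed at C8.

Step 4
Reactants: 6 cis-γ-(4-nitrobenzoyloxy)carvone
Product: 7 cis-γ-hydroxycarvone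
Conditions: K2CO3 (cat.), MeOH, 0 °C
Reagents that add atoms: none
Why: Base-catalysed transesterification of the electron-poor aryl ester (methanolysis) frees the alcohol with the C8–O bond intact, so the configuration set in step 3 is kept.

Step 5
Reactants: 7 cis-γ-hydroxycarvone
Product: 8 cis-γ-(tert-butyldimethylsilyloxy)carvone
Conditions: t-BuMe2SiCl, imidazole, DMF, rt
Reagents that add atoms: tert-butyldimethylsilyl chloride, CC(C)(C)[Si](C)(C)Cl
Why: Standard silylation of a secondary alcohol gives an ether that survives the hydride, enolate and Lewis acid steps and adds bulk to the α-face for step 6.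

Step 6
Reactants: 8 cis-γ-(tert-butyldimethylsilyloxy)carvone; 9 benzyl chloromethyl ether
Product: 11 cyclohexanone with quaternary C10 (CH2OBn β; CH3 α; C8–OSi α; C7 isopropenyl α), via lithium enolate 10 (not isolated)
Conditions: LiBH(s-Bu)3, THF, −78 °C; then 9, DMPU, −78 → 0 °C
Reagents that add atoms: benzyl chloromethyl ether (9), ClCOCc1ccccc1
Why: Conjugate reduction–enolate alkylation, in which the bulky borohydride adds hydride to the unsubstituted β-carbon C9 and the regiodefined tetrasubstituted enolate 10 is C-alkylated by the α-chloro ether on the face opposite to the cis-related C7 isopropenyl and C8 silyloxy groups (one of them is axial in either half-chair), which sets C10 with CH2OBn β and CH3 α.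

Step 7
Reactants: 11 cyclohexanone with quaternary C10
Product: 12 ring B ε-lactone (oxepan-2-one; C5 carbonyl, C10–O bond; substituents as in 11)
Conditions: Me3SiOOSiMe3, Me3SiOTf (cat.), CH2Cl2, −40 → −20 °C
Reagents that add atoms: bis(trimethylsilyl) peroxide, C[Si](C)(C)OO[Si](C)(C)C
Why: The silyl triflate activates the C5 carbonyl, the silyl peroxide adds to give a silylated Criegee-type peroxy adduct, and this collapses by migration of the antiperiplanar, fully substituted α-carbon C10 from carbon C5 to the peroxide oxygen with loss of a silyloxy group (Baeyer–Villiger oxidation in its silyl peroxide variant, the closest precedent being oxygen insertion into α-quaternary cyclohexanones that carry alkenes). Ring B is closed by a 1,2-shift ring enlargement from six to seven members and not by an endo or exo cyclisation, so no medium-ring closure has to be paid for. No new stereocentre is formed, and C10 migrates with retention, so the configuration set in step 6 is carried into the C10–O bond. The step needs regioselectivity (C10 and not the C6 methylene must migrate), which the higher migratory aptitude of the quaternary carbon secures, and chemoselectivity for the ketone over the isopropenyl group, which is secured because no peracid is present and the silyl peroxide is a nucleophilic, not an electrophilic, oxidant. The low temperature and the catalytic amount of silyl triflate should leave the silyl ether, the benzyl ether and the alkene untouched.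

Step 8
Reactants: 12 ring B ε-lactone
Product: 13 cyclic ketene acetal diphenyl phosphate (C5=C6; phosphate on the C5 oxygen)
Conditions: KN(SiMe3)2, (PhO)2P(O)Cl, THF/DMPU, −78 °C
Reagents that add atoms: diphenyl chlorophosphate, O=P(Cl)(Oc1ccccc1)Oc1ccccc1
Why: O-Phosphorylation of the lactone enolate (ketene acetal phosphate formation), in which deprotonation at C6 in the presence of the chlorophosphate traps the enolate on oxygen and so activates C5 for cross-coupling while the C5–O–C10 ring stays closed.

Step 9
Reactants: 13 cyclic ketene acetal diphenyl phosphate; 14 tributyl[(trimethylsilyl)ethynyl]stannane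
Product: 15 2-alkynyl oxepene (C5–C≡C–SiMe3; C5=C6 enol ether)
Conditions: Pd(PPh3)4 (cat.), LiCl, THF, 65 °C
Reagents that add atoms: tributyl[(trimethylsilyl)ethynyl]stannane (14), CCCC[Sn](CCCC)(CCCC)C#C[Si](C)(C)C
Why: Stille coupling, in which zerovalent palladium inserts into the C5–O(phosphate) bond, the alkynyl group is transferred from tin in preference to butyl, and reductive elimination forms the C5–C4 bond, with chloride assisting turnover as for enol triflates.

Step 10
Reactants: 15 2-alkynyl oxepene
Product: 16 C5 methyl ketal with C6 β-hydroxyl (C5 epimer mixture)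
Conditions: dimethyldioxirane (acetone solution), MeOH, CH2Cl2, −78 → 0 °C
Reagents that add atoms: dimethyldioxirane, CC1(C)OO1; methanol, CO
Why: Epoxidation of the electron-rich enol ether by the dioxirane on the β-face, anti to the allylic C7 isopropenyl group, and opening of the labile anomeric epoxide by methanol (glycal-epoxide chemistry) give the C6 β-alcohol, trans to C7, while the far less nucleophilic isopropenyl alkene is untouched at low temperature.

Step 11
Reactants: 16 C5 methyl ketal with C6 β-hydroxyl
Product: 17 C6 triethylsilyl ether of the methyl ketal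
Conditions: Et3SiCl, imidazole, DMAP (cat.), DMF, rt
Reagents that add atoms: chlorotriethylsilane, CC[Si](Cl)(CC)CC
Why: Silylation of the secondary alcohol puts a bulky group on the β-face next to C5 that can later be removed without loss of the C8 silyl ether.

Step 12
Reactants: 17 C6 triethylsilyl ether of the methyl ketal
Product: 18 oxepane with C5–H α and C5 alkynyl β (cis to C1 and to the C6 oxygen)
Conditions: Et3SiH, Me3SiOTf (cat.), CH2Cl2, −78 → −40 °C
Reagents that add atoms: none
Why: Silane reduction of a ketal (as in C-glycoside synthesis), in which the silyl triflate ionises the C5 methoxy group to the ring B oxocarbenium ion and Et3SiH should deliver hydride to its α-face because both atoms that flank the C5=O+ unit carry their larger group on the β-face (C6–OSiEt3 and C10–CH2OBn), which sets C5.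

Step 13
Reactants: 18 oxepane alkyne
Product: 19 allylic alcohol (C12–OH on the former isopropenyl methyl)
Conditions: SeO2 (cat.), t-BuOOH, CH2Cl2, rt
Reagents that add atoms: tert-butyl hydroperoxide, CC(C)(C)OO
Why: Allylic oxidation with SeO2 (ene reaction then [2,3]-sigmatropic shift) attacks the methyl group of the 1,1-disubstituted alkene in preference to the ring methine, and the hydroperoxide re-oxidises selenium so that the reaction should stop mainly at the allylic alcohol.

Step 14
Reactants: 19 allylic alcohol
Product: 20 C6,C12-diol with terminal alkyne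
Conditions: K2CO3 (cat.), MeOH, rt; then camphorsulfonic acid (cat.), 0 °C
Reagents that add atoms: none
Why: Two solvolyses in one flask, in which methoxide cleaves the C(sp)–Si bond and mild acid in methanol then removes the triethylsilyl ether, which is far more labile than the hindered secondary tert-butyldimethylsilyl ether at C8.

Step 15
Reactants: 20 C6,C12-diol
Product: 21 α-methylene γ-lactone (ring C, trans-fused: C6–O β, C7–C11 α)
Conditions: TEMPO (cat.), PhI(OAc)2, CH2Cl2, rt
Reagents that add atoms: none
Why: Oxidative lactonisation of a 1,4-diol, in which the oxoammonium salt from TEMPO oxidises the primary allylic alcohol to the enal, the C6 hydroxyl closes the five-membered lactol and a second oxidation gives the lactone, while the silyl ether on C8 rules out the isomeric lactone to C8 and the benzyl ether keeps C1 out of play.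

Step 16
Reactants: 21 α-methylene γ-lactone
Product: 22 primary C1 alcohol
Conditions: DDQ, CH2Cl2/H2O, 525 nm light, rt
Reagents that add atoms: none
Why: Photo-oxidative debenzylation, in which excited DDQ removes hydride from the benzylic position and water cleaves the resulting oxocarbenium ion, a method that tolerates the alkyne, the electron-poor alkene and the silyl ether where hydrogenolysis would not.

Step 17
Reactants: 22 primary C1 alcohol
Product: 23 C1 aldehyde
Conditions: Dess–Martin periodinane, pyridine, CH2Cl2, rt
Reagents that add atoms: none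
Why: Dess–Martin oxidation of the neopentyl primary alcohol gives an aldehyde that has no α-hydrogen and so cannot epimerise or eliminate.

Step 18
Reactants: 23 C1 aldehyde; 24 vinyl bromide
Product: 25 vinyl carbinol (C1 epimer mixture)
Conditions: CrCl2, NiCl2 (cat.), DMF, rt
Reagents that add atoms: vinyl bromide (24), C=CBr
Why: Nozaki–Hiyama–Kishi reaction, in which the vinylchromium species formed with nickel catalysis adds to the aldehyde only and leaves the lactone, its exocyclic alkene and the alkyne untouched, the new C1 centre being uncontrolled because it is oxidised in the next step.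

Step 19
Reactants: 25 vinyl carbinol
Product: 26 C10 vinyl ketone
Conditions: Dess–Martin periodinane, pyridine, CH2Cl2, 0 °C
Reagents that add atoms: none
Why: Dess–Martin oxidation of the allylic alcohol gives the vinyl ketone under buffered, non-nucleophilic conditions that avoid conjugate addition.

Step 20
Reactants: 26 C10 vinyl ketone; 27 ethylene
Product: 29 tricyclic dienone silyl ether (rings A B C complete; C8–OSi α), via diene 28 (not isolated)
Conditions: second-generation Hoveyda–Grubbs catalyst (cat.), ethylene (1 atm), toluene, 40 °C; then argon purge, 70 °C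
Reagents that add atoms: ethylene (27), C=C
Why: Enyne cross-metathesis with ethylene turns the terminal alkyne into the 2-substituted buta-1,3-diene 28, and after removal of ethylene the catalyst initiates on the monosubstituted diene terminus C3 and the resulting vinylcarbene closes onto the vinyl ketone (ring-closing metathesis, the carbene-plus-enone step known from enyne and enone cross-metathesis cascades) to form the cis C2=C3 bond of the seven-membered ring A, which is possible because the C5 and C10 arms are cis on ring B.

Step 21
Reactants: 29 tricyclic dienone silyl ether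
Product: 30 tricyclic C8 alcohol
Conditions: HF·pyridine, pyridine, THF, 0 °C → rt
Reagents that add atoms: none
Why: Fluoride-mediated desilylation under acidic, non-basic conditions, so that no alkoxide is formed that could translactonise to C8 or add to the enone systems.

Step 22
Reactants: 30 tricyclic C8 alcohol; 31 angelic acid
Product: 32 target CNP0282559.1
Conditions: 31, 2,4,6-Cl3C6H2COCl, Et3N, toluene, rt; then 30, 75 °C
Reagents that add atoms: angelic acid (31), C/C=C(/C)C(=O)O
Why: Yamaguchi-type esterification through the mixed anhydride of angelic acid without a nucleophilic catalyst, which should acylate the hindered secondary alcohol while avoiding Z-to-E isomerisation to the tiglate.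

**Compound list**
1 | (R)-carvone, (5R)-2-methyl-5-(prop-1-en-2-yl)cyclohex-2-en-1-one | CC1=CC[C@@H](C(C)=C)CC1=O | starting material
2 | 1-(trimethylsilyloxy)-2-methyl-5-isopropenylcyclohexa-1,3-diene, C7 as in 1 | CC1=C(O[Si](C)(C)C)C[C@H](C(C)=C)C=C1 | intermediate
3 | endoperoxide (not isolated): 1-trimethylsilyloxy-2,3-dioxabicyclo[2.2.2]oct-5-ene, O–O bridge C5 to C8 anti to the isopropenyl group | C[Si](C)(C)O[C@]12C[C@H](C(C)=C)[C@H](C=C1C)OO2 | intermediate
4 | γ-hydroperoxy enone (not isolated), C8–OOH trans to C7 isopropenyl | O=C1C[C@H](C(C)=C)[C@@H](OO)C=C1C | intermediate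
5 | trans-γ-hydroxycarvone, C8–OH trans to C7 isopropenyl | O=C1C[C@H](C(C)=C)[C@@H](O)C=C1C | intermediate
6 | cis-γ-(4-nitrobenzoyloxy)carvone | O=C1C[C@H](C(C)=C)[C@H](OC(=O)c2ccc(cc2)[N+](=O)[O-])C=C1C | intermediate
7 | cis-γ-hydroxycarvone | O=C1C[C@H](C(C)=C)[C@H](O)C=C1C | intermediate
8 | cis-γ-(tert-butyldimethylsilyloxy)carvone | O=C1C[C@H](C(C)=C)[C@H](O[Si](C)(C)C(C)(C)C)C=C1C | intermediate
9 | benzyl chloromethyl ether | ClCOCc1ccccc1 | starting material
10 | lithium enolate (not isolated), C5–OLi, C5=C10 | [Li]OC1=C(C)C[C@@H](O[Si](C)(C)C(C)(C)C)[C@@H](C(C)=C)C1 | intermediate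
11 | 2-(benzyloxymethyl)-2-methyl-4-(tert-butyldimethylsilyloxy)-5-isopropenylcyclohexanone; CH2OBn trans to the cis-related silyloxy and isopropenyl groups | O=C1C[C@H](C(C)=C)[C@H](O[Si](C)(C)C(C)(C)C)C[C@@]1(C)COCc1ccccc1 | intermediate
12 | ring B ε-lactone: 7-(benzyloxymethyl)-7-methyl-5-(tert-butyldimethylsilyloxy)-4-isopropenyloxepan-2-one, configuration as in 11 | O=C1C[C@H](C(C)=C)[C@H](O[Si](C)(C)C(C)(C)C)C[C@@](C)(COCc2ccccc2)O1 | intermediate
13 | cyclic ketene acetal diphenyl phosphate of 12 (C5=C6) | O=P(Oc1ccccc1)(Oc1ccccc1)OC1=C[C@H](C(C)=C)[C@H](O[Si](C)(C)C(C)(C)C)C[C@@](C)(COCc2ccccc2)O1 | intermediate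
14 | tributyl[(trimethylsilyl)ethynyl]stannane | CCCC[Sn](CCCC)(CCCC)C#C[Si](C)(C)C | starting material
15 | 2-(trimethylsilylethynyl)oxepene (C5=C6 enol ether) | C[Si](C)(C)C#CC1=C[C@H](C(C)=C)[C@H](O[Si](C)(C)C(C)(C)C)C[C@@](C)(COCc2ccccc2)O1 | intermediate
16 | C5 methyl ketal, C6 β-hydroxyl (trans to C7 isopropenyl), C5 epimers | COC1(C#C[Si](C)(C)C)[C@@H](O)[C@H](C(C)=C)[C@H](O[Si](C)(C)C(C)(C)C)C[C@@](C)(COCc2ccccc2)O1 | intermediate
17 | C6 triethylsilyl ether of 16 | COC1(C#C[Si](C)(C)C)[C@@H](O[Si](CC)(CC)CC)[C@H](C(C)=C)[C@H](O[Si](C)(C)C(C)(C)C)C[C@@](C)(COCc2ccccc2)O1 | intermediate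
18 | oxepane: C5–H α, C5 alkynyl β, C6–OSiEt3 β, C7 isopropenyl α, C8–OSi α, C10 CH2OBn β and CH3 α | C[Si](C)(C)C#C[C@H]1[C@@H](O[Si](CC)(CC)CC)[C@H](C(C)=C)[C@H](O[Si](C)(C)C(C)(C)C)C[C@@](C)(COCc2ccccc2)O1 | intermediate
19 | allylic alcohol of 18 (C11(=C13H2)–C12H2OH) | C[Si](C)(C)C#C[C@H]1[C@@H](O[Si](CC)(CC)CC)[C@H](C(CO)=C)[C@H](O[Si](C)(C)C(C)(C)C)C[C@@](C)(COCc2ccccc2)O1 | intermediate
20 | C6,C12-diol with terminal C5 alkyne | C#C[C@H]1[C@@H](O)[C@H](C(CO)=C)[C@H](O[Si](C)(C)C(C)(C)C)C[C@@](C)(COCc2ccccc2)O1 | intermediate
21 | α-methylene γ-lactone (rings B and C), C1 benzyl ether | C#C[C@H]1[C@H]2OC(=O)C(=C)[C@@H]2[C@H](O[Si](C)(C)C(C)(C)C)C[C@@](C)(COCc3ccccc3)O1 | intermediate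
22 | primary C1 alcohol | C#C[C@H]1[C@H]2OC(=O)C(=C)[C@@H]2[C@H](O[Si](C)(C)C(C)(C)C)C[C@@](C)(CO)O1 | intermediate
23 | C1 aldehyde | C#C[C@H]1[C@H]2OC(=O)C(=C)[C@@H]2[C@H](O[Si](C)(C)C(C)(C)C)C[C@@](C)(C=O)O1 | intermediate
24 | vinyl bromide | C=CBr | starting material
25 | vinyl carbinol, C1 epimers | C#C[C@H]1[C@H]2OC(=O)C(=C)[C@@H]2[C@H](O[Si](C)(C)C(C)(C)C)C[C@@](C)(C(O)C=C)O1 | intermediate
26 | C10 vinyl ketone with C5 alkyne | C#C[C@H]1[C@H]2OC(=O)C(=C)[C@@H]2[C@H](O[Si](C)(C)C(C)(C)C)C[C@@](C)(C(=O)C=C)O1 | intermediate
27 | ethylene | C=C | starting material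
28 | diene (not isolated): C5 buta-1,3-dien-2-yl, C10 vinyl ketone | C=CC(=C)[C@H]1[C@H]2OC(=O)C(=C)[C@@H]2[C@H](O[Si](C)(C)C(C)(C)C)C[C@@](C)(C(=O)C=C)O1 | intermediate
29 | tricyclic dienone, C8 tert-butyldimethylsilyl ether | C=C1C(=O)O[C@H]2[C@H]1[C@H](O[Si](C)(C)C(C)(C)C)C[C@]1(C)O[C@H]2C(=C)C=CC1=O | intermediate
30 | tricyclic C8 alcohol | C=C1C(=O)O[C@H]2[C@H]1[C@H](O)C[C@]1(C)O[C@H]2C(=C)C=CC1=O | intermediate
31 | angelic acid, (Z)-2-methylbut-2-enoic acid | C/C=C(/C)C(=O)O | starting material
32 | CNP0282559.1, (5S,6S,7R,8R,10S) in the numbering above, C8 angelate | C=C1C(=O)O[C@H]2[C@H]1[C@H](OC(=O)/C(C)=C\C)C[C@]1(C)O[C@H]2C(=C)C=CC1=O | target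

**Step count and risks**
Total step count: 22. Longest linear sequence: 22 steps from (R)-carvone (the route is fully linear).

Steps most likely to fail:

1. Step 7. The silyl triflate may trigger attack of the isopropenyl π-bond on the activated C5 carbonyl (Prins-type closure) or loss of the C8 silyl ether, or the peroxide may fail to add to the hindered carbonyl. The fallback keeps the same oxygen insertion but masks the alkene and uses a peracid. It sets out from 11: bromine addition to the isopropenyl group (pyridinium tribromide, CH2Cl2, −78 °C) gives the dibromo ketone F1. Buffered peracid Baeyer–Villiger oxidation (m-chloroperbenzoic acid, NaHCO3, CH2Cl2), now without Lewis acid and with nothing left to epoxidise, gives the dibromo lactone F2. Zinc dust with NH4Cl in ethanol restores the alkene, and the route is rejoined at 12.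

2. Step 12. Hydride may be delivered to the ring B oxocarbenium ion from the β-face, which would give the C5 epimer, or the cation may be captured by the isopropenyl group. The fallback reverses the order in which hydrogen and carbon are placed on C5, so that the carbon nucleophile enters on the face the hydride prefers. It sets out from 12: enolate hydroxylation (KN(SiMe3)2, then 2-(phenylsulfonyl)-3-phenyloxaziridine, THF, −78 °C) anti to C7 gives the α-hydroxy lactone F3. Silylation (Et3SiCl, imidazole) gives the silyloxy lactone F4. Reductive acetylation (i-Bu2AlH, −78 °C, then Ac2O, pyridine, DMAP) gives the α-acetoxy ether F5 with ring B still closed. BF3·OEt2-promoted alkynylation with stannane 14 then arrives at 18.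

3. Step 20. The ruthenium vinylcarbene formed on the diene may fail to engage the electron-poor, neopentyl-type vinyl ketone, so that the diene dimerises or adds to the enone in a thermal Diels–Alder reaction instead of closing ring A. The fallback closes ring A at the alcohol oxidation level. It sets out from 25: ethylene cross-metathesis of the alkyne (second-generation Hoveyda–Grubbs catalyst, ethylene, toluene) gives the diene carbinol F6. Ring-closing metathesis, with the catalyst now loading on the electron-rich allylic alcohol alkene (second-generation Grubbs catalyst, CH2Cl2, 40 °C), gives the bridged dienol F7. Oxidation of the doubly allylic alcohol with MnO2 returns to 29.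

Further compounds
F1 | step 7 | dibromo ketone, 11 with the isopropenyl group as its 1,2-dibromide (C11 epimers) | O=C1C[C@H](C(C)(Br)CBr)[C@H](O[Si](C)(C)C(C)(C)C)C[C@@]1(C)COCc1ccccc1
F2 | step 7 | dibromo lactone, 12 with the isopropenyl group as its 1,2-dibromide | O=C1C[C@H](C(C)(Br)CBr)[C@H](O[Si](C)(C)C(C)(C)C)C[C@@](C)(COCc2ccccc2)O1
F3 | step 12 | α-hydroxy lactone, 12 with C6 β-OH | O=C1[C@@H](O)[C@H](C(C)=C)[C@H](O[Si](C)(C)C(C)(C)C)C[C@@](C)(COCc2ccccc2)O1
F4 | step 12 | silyloxy lactone, C6 triethylsilyl ether of F3 | O=C1[C@@H](O[Si](CC)(CC)CC)[C@H](C(C)=C)[C@H](O[Si](C)(C)C(C)(C)C)C[C@@](C)(COCc2ccccc2)O1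
F5 | step 12 | α-acetoxy ether, C5 acetate of the lactol of F4 (C5 epimers) | CC(=O)OC1[C@@H](O[Si](CC)(CC)CC)[C@H](C(C)=C)[C@H](O[Si](C)(C)C(C)(C)C)C[C@@](C)(COCc2ccccc2)O1
F6 | step 20 | diene carbinol, 25 with the alkyne converted to buta-1,3-dien-2-yl (C1 epimers) | C=CC(=C)[C@H]1[C@H]2OC(=O)C(=C)[C@@H]2[C@H](O[Si](C)(C)C(C)(C)C)C[C@@](C)(C(O)C=C)O1
F7 | step 20 | bridged dienol, 29 with C1 as carbinol (C1 epimers) | C=C1C(=O)O[C@H]2[C@H]1[C@H](O[Si](C)(C)C(C)(C)C)C[C@]1(C)O[C@H]2C(=C)C=CC1O
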